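Numbering: C1 tertiary carbinol, C2/C3 acetoxy carbons, C4=C5, C6 benzoyloxy carbon, C7 the CH2OBz carbon. Once C7 is raised to a carboxyl, the array C7–C1–C6–C5=C4 of the cyclohexene ring is a γ,δ-unsaturated acid. C1–C6 is therefore disconnected by a retro-Ireland–Claisen step. The precursor is not a carbocycle but a sugar δ-lactone (C7–O–C4) bearing a (Z)-2-benzoyloxyvinyl group (C5=C6). One boat-locked [3,3] shift closes the cyclohexene, sets quaternary C1 and C6, places C4=C5 and delivers the C6 benzoate. It is paid for by the sacrificial C4–O stereocentre, and either C1 epimer of the lactone converges. All seven carbons come from D-arabinose plus acetylene.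

Key step: step 4

Remark on numbering: target numbering is used for every intermediate. Arabinose C1, C2, C3, C4, C5 become C4, C3, C2, C1, C7, and the acetylene carbons become C5 and C6. With the cyclohexene drawn C1→C6 clockwise, C7 and O2 point up, and O1, O3 and O6 point down.
Assumption: 2,3,4-tri-O-benzyl-D-arabinopyranose (1) is taken as a catalogue carbohydrate building block, used as the anomeric mixture.

Step 1
Reactants: 1 2,3,4-tri-O-benzyl-D-arabinopyranose; 2 ethynylmagnesium bromide
Product: 3 4,5,6-tri-O-benzyl-1,2-dideoxy-D-gluco-hept-1-ynitol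
Conditions: HC≡CMgBr/ZnBr2 (→ HC≡CZnBr, 5 equiv), THF/Et2O, 0 °C; then 1, −20 °C → rt; aq NH4Cl
Reagents that add atoms: ethynylmagnesium bromide (2), C#C[Mg]Br
Why: Cram-chelate addition of an alkynylzinc halide to the ring-opened α-benzyloxy aldehyde form of the lactol, in which the metal bridges the C4 carbonyl oxygen and O3 and the alkynyl group enters opposite the C2 chain, should give the 3,4-syn (D-gluco) propargylic carbinol at C4 that later steers the key step.

Step 2
Reactants: 3 4,5,6-tri-O-benzyl-1,2-dideoxy-D-gluco-hept-1-ynitol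
Product: 5 2,3,4-tri-O-benzyl-6,7-dideoxy-L-gulo-hept-6-ynono-1,5-lactone, via lactol 4 (not isolated)
Conditions: TEMPO (0.2 equiv), PhI(OAc)2 (2.5 equiv), CH2Cl2, rt
Reagents that add atoms: none
Why: In this TEMPO/PhI(OAc)2 oxidative lactonisation of a 1,5-diol the primary C7–OH is oxidised faster than the secondary propargylic C4–OH, the hydroxy aldehyde closes to lactol 4 and is oxidised on, the benzyl group on O3 excludes a γ-lactone, and no stereocentre is touched (epimerisation at C1 would be harmless).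

Step 3
Reactants: 5 2,3,4-tri-O-benzyl-6,7-dideoxy-L-gulo-hept-6-ynono-1,5-lactone; 6 benzoic acid
Product: 7 (Z)-7-O-benzoyl-2,3,4-tri-O-benzyl-6-deoxy-L-gulo-hept-6-enono-1,5-lactone (lactone 5 with the ethynyl group turned into a (Z)-2-benzoyloxyvinyl group)
Conditions: PhCO2H (1.1 equiv), [Ru(cod)(η3-methallyl)2] (3 mol %), dppb (3 mol %), toluene, 60 °C
Reagents that add atoms: benzoic acid (6), O=C(O)c1ccccc1
Why: Ruthenium-vinylidene anti-Markovnikov hydroacyloxylation of a terminal alkyne, known also for propargylic oxygen-substituted alkynes, lets benzoate attack the terminal carbon C6 and should give the (Z)-enol ester under neutral conditions that leave lactone and benzyl ethers untouched.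

Step 4
Reactants: 7 (Z)-7-O-benzoyl-2,3,4-tri-O-benzyl-6-deoxy-L-gulo-hept-6-enono-1,5-lactone
Product: 10 (1S,2S,3R,6S)-6-benzoyloxy-1,2,3-tris(benzyloxy)cyclohex-4-ene-1-carboxylic acid, via silyl ketene acetal 8 (not isolated), via trimethylsilyl ester 9 (not isolated)
Conditions: LiHMDS (1.5 equiv) added to 7 + TMSCl/Et3N (6 equiv), THF, −78 °C; solvent change to toluene, 110 °C; 1 M HCl/THF, 0 °C
Reagents that add atoms: chlorotrimethylsilane, C[Si](C)(C)Cl (its silicon is found in 8 and 9 only)
Why: LiHMDS removes C1–H of the lactone in the presence of TMSCl, so the enolate is silylated at once to the cyclic ketene acetal 8, which on heating undergoes a concerted suprafacial [3,3]-sigmatropic shift (C1–C6 forms while C4–O breaks) to silyl ester 9, hydrolysed on work-up. This is the Ireland–Claisen rearrangement in its known lactone-to-cycloalkene variant (silyl ketene acetals of alkenyl lactones), and an oxygen donor on the allyl terminus, as in glycal esters, is known to be tolerated and to accelerate the shift. The cyclohexene is closed pericyclically through the only reachable boat-like bicyclo[2.2.2]-type transition state, in which the C2–C3 tether holds C3 on the inner side of the allyl unit and so gives the cis ring alkene C4=C5, while the six-membered lactone opens. C1 is controlled by the C4–O stereocentre, because the vinyl arm reaches only the lactone face on which it stands (syn to O3, anti to O2), which places C7 cis to O2 and O1 trans to O2, and because C1 is planar in 8 both C1 epimers of 7 converge. C6 is controlled by the Z geometry of the enol benzoate inside the boat, which places O6 cis to O1. The step needs silylation to outrun β-elimination of the O2 benzyloxy group, which the internal TMSCl quench at −78 °C should secure, while the hindered non-nucleophilic base spares the enol benzoate and no other acidic C–H or [3,3] array is present.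

Step 5
Reactants: 10 (1S,2S,3R,6S)-6-benzoyloxy-1,2,3-tris(benzyloxy)cyclohex-4-ene-1-carboxylic acid
Product: 11 (1S,2S,3R,6S)-6-benzoyloxy-1,2,3-tris(benzyloxy)-1-(hydroxymethyl)cyclohex-4-ene
Conditions: BH3·THF (2.5 equiv), THF, 0 °C → rt; H2O
Reagents that add atoms: none
Why: Chemoselective borane reduction of a carboxylic acid through its acyloxyborane is faster than reduction of the benzoate or hydroboration of the hindered C4=C5 alkene, which is deactivated by two allylic oxygens, and a possible 1,3-benzoyl shift from O6 to O7 would be levelled out in step 6.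

Step 6
Reactants: 11 (1S,2S,3R,6S)-6-benzoyloxy-1,2,3-tris(benzyloxy)-1-(hydroxymethyl)cyclohex-4-ene
Product: 12 [(1S,2S,3R,6S)-6-benzoyloxy-1,2,3-tris(benzyloxy)cyclohex-4-en-1-yl]methyl benzoate
Conditions: BzCl (1.5 equiv), pyridine, DMAP (cat.), CH2Cl2, 0 °C → rt
Reagents that add atoms: benzoyl chloride, O=C(Cl)c1ccccc1
Why: DMAP-catalysed acylation of the only free hydroxyl group installs the C7 benzoate without touching any stereocentre.

Step 7
Reactants: 12 [(1S,2S,3R,6S)-6-benzoyloxy-1,2,3-tris(benzyloxy)cyclohex-4-en-1-yl]methyl benzoate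
Product: 13 (6-benzoyloxy-1,2,3-trihydroxycyclohex-4-en-1-yl)methyl benzoate, all stereocentres as in 14
Conditions: BCl3 (6 equiv), C6HMe5 (9 equiv), CH2Cl2, −78 °C; MeOH quench
Reagents that add atoms: none
Why: Lewis-acid debenzylation with BCl3 and pentamethylbenzene as Friedel–Crafts scavenger for the benzyl cation cleaves all three ethers at the benzylic C–O bond, so the ring stereocentres are untouched, and unlike hydrogenolysis it spares the alkene and both benzoates, as known for benzylated cyclohexene polyols.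

Step 8
Reactants: 13 (6-benzoyloxy-1,2,3-trihydroxycyclohex-4-en-1-yl)methyl benzoate
Product: 14 [(1S,2S,3R,6S)-2,3-diacetoxy-6-benzoyloxy-1-hydroxycyclohex-4-en-1-yl]methyl benzoate
Conditions: Ac2O (5 equiv), pyridine, 0 °C → rt
Reagents that add atoms: acetic anhydride, CC(=O)OC(C)=O
Why: Selective O-acetylation, in which the two secondary alcohols O2–H and O3–H react with Ac2O/pyridine while the hindered tertiary C1–OH stays free without forcing conditions.

Compound list
1 | 2,3,4-tri-O-benzyl-D-arabinopyranose (anomeric mixture) | OC1[C@@H](OCc2ccccc2)[C@H](OCc2ccccc2)[C@H](OCc2ccccc2)CO1 | starting material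
2 | ethynylmagnesium bromide | C#C[Mg]Br | starting material
3 | 4,5,6-tri-O-benzyl-1,2-dideoxy-D-gluco-hept-1-ynitol | C#C[C@H](O)[C@@H](OCc1ccccc1)[C@H](OCc1ccccc1)[C@H](OCc1ccccc1)CO | intermediate
4 | 2,3,4-tri-O-benzyl-6,7-dideoxy-L-gulo-hept-6-ynopyranose (lactol, anomeric mixture) | C#C[C@H]1[C@@H](OCc2ccccc2)[C@H](OCc2ccccc2)[C@H](OCc2ccccc2)C(O)O1 | intermediate
5 | 2,3,4-tri-O-benzyl-6,7-dideoxy-L-gulo-hept-6-ynono-1,5-lactone | C#C[C@H]1[C@@H](OCc2ccccc2)[C@H](OCc2ccccc2)[C@H](OCc2ccccc2)C(=O)O1 | intermediate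
6 | benzoic acid | O=C(O)c1ccccc1 | starting material
7 | (Z)-7-O-benzoyl-2,3,4-tri-O-benzyl-6-deoxy-L-gulo-hept-6-enono-1,5-lactone | O=C(O/C=C\[C@H]1[C@@H](OCc2ccccc2)[C@H](OCc2ccccc2)[C@H](OCc2ccccc2)C(=O)O1)c1ccccc1 | intermediate
8 | cyclic trimethylsilyl ketene acetal of 7 (C7(OTMS)=C1(OBn)) | O=C(O/C=C\[C@H]1[C@@H](OCc2ccccc2)[C@H](OCc2ccccc2)C(OCc2ccccc2)=C(O[Si](C)(C)C)O1)c1ccccc1 | intermediate
9 | trimethylsilyl ester of acid 10 | c1ccccc1CO[C@@H]1C=C[C@H](OC(=O)c2ccccc2)[C@@](OCc2ccccc2)(C(=O)O[Si](C)(C)C)[C@H]1OCc1ccccc1 | intermediate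
10 | (1S,2S,3R,6S)-6-benzoyloxy-1,2,3-tris(benzyloxy)cyclohex-4-ene-1-carboxylic acid | c1ccccc1CO[C@@H]1C=C[C@H](OC(=O)c2ccccc2)[C@@](OCc2ccccc2)(C(=O)O)[C@H]1OCc1ccccc1 | intermediate
11 | (1S,2S,3R,6S)-6-benzoyloxy-1,2,3-tris(benzyloxy)-1-(hydroxymethyl)cyclohex-4-ene | c1ccccc1CO[C@@H]1C=C[C@H](OC(=O)c2ccccc2)[C@@](OCc2ccccc2)(CO)[C@H]1OCc1ccccc1 | intermediate
12 | [(1S,2S,3R,6S)-6-benzoyloxy-1,2,3-tris(benzyloxy)cyclohex-4-en-1-yl]methyl benzoate | c1ccccc1CO[C@@H]1C=C[C@H](OC(=O)c2ccccc2)[C@@](OCc2ccccc2)(COC(=O)c2ccccc2)[C@H]1OCc1ccccc1 | intermediate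
13 | (6-benzoyloxy-1,2,3-trihydroxycyclohex-4-en-1-yl)methyl benzoate, stereocentres as in 14 | O[C@@H]1C=C[C@H](OC(=O)c2ccccc2)[C@@](O)(COC(=O)c2ccccc2)[C@H]1O | intermediate
14 | [(1S,2S,3R,6S)-2,3-diacetoxy-6-benzoyloxy-1-hydroxycyclohex-4-en-1-yl]methyl benzoate | CC(=O)O[C@@H]1C=C[C@H](OC(=O)c2ccccc2)[C@@](O)(COC(=O)c2ccccc2)[C@H]1OC(C)=O | target

Total step count: 8. Longest linear sequence: 8 steps (1 → 14).

Steps most likely to fail

Step 4. The O2 benzyloxy group may be lost by β-elimination from the lithium enolate before silylation. Alternatively, the labile silyl ketene acetal may decay if allylic strain between the Z-benzoyloxy group and C3 slows the shift. The fallback forms the same bond from a neutral, heat-stable enol ether instead of an enolate.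
- It sets out from 5, which DIBAL-H (toluene, −78 °C) reduces to lactol 4.
- Ms2O/Et3N gives the anomeric mesylate F1, and DBU eliminates it to the 2-benzyloxyglycal 1,5-anhydro-2,3,4-tri-O-benzyl-6,7-dideoxy-L-xylo-hept-1-en-6-ynitol F2.
- Hydroacyloxylation with 6 as in step 3 gives the (Z)-enol benzoate glycal F3.
- Heating in o-dichlorobenzene (180–220 °C) brings about the thermal Claisen rearrangement known for 5-alkenyl glycals, through the same boat, to the cyclohexenecarbaldehyde F4.
- NaBH4 (MeOH, 0 °C) comes back to the route at 11.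

Step 1. Facial selectivity may be poor if chelation of the α-benzyloxy aldehyde is incomplete, so that much of the C4 epimer forms. The fallback corrects the centre by inversion instead of relying on facial control.
- It sets out from 1, which is treated with plain HC≡CMgBr in THF, and the epimers are separated.
- The D-manno diol F5 is oxidised as in step 2, via the epimeric lactol F6, to the D-manno lactone F7.
- LiOH (THF/H2O) opens it to the hydroxy acid F8.
- Mitsunobu lactonisation (PPh3, DIAD, toluene, high dilution) lets the carboxylate displace the activated propargylic oxygen with inversion at C4. This comes back to the route at 5.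

Step 3. Regio- or Z-selectivity may be lost, or the propargylic C4–O bond may ionise at ruthenium. The fallback separates C–B and C–O bond formation.
- It sets out from 5, which undergoes rhodium-catalysed trans-hydroboration ([Rh(cod)Cl]2, PiPr3, Et3N, HBpin) to the (Z)-alkenyl pinacol boronate F9.
- KHF2 (aq MeOH) converts it into the potassium (Z)-alkenyltrifluoroborate F10.
- A copper-catalysed Chan–Lam-type oxidative coupling with 6 (CuBr, DMAP, O2, 4 Å MS) proceeds with retention of the alkene geometry and comes back to the route at 7.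

Further compounds
F1 | step 4 | 2,3,4-tri-O-benzyl-6,7-dideoxy-L-gulo-hept-6-ynopyranosyl methanesulfonate | C#C[C@H]1[C@@H](OCc2ccccc2)[C@H](OCc2ccccc2)[C@H](OCc2ccccc2)C(OS(C)(=O)=O)O1
F2 | step 4 | 1,5-anhydro-2,3,4-tri-O-benzyl-6,7-dideoxy-L-xylo-hept-1-en-6-ynitol | C#C[C@H]1[C@@H](OCc2ccccc2)[C@H](OCc2ccccc2)C(OCc2ccccc2)=CO1
F3 | step 4 | glycal F2 with the ethynyl group turned into a (Z)-2-benzoyloxyvinyl group | O=C(O/C=C\[C@H]1[C@@H](OCc2ccccc2)[C@H](OCc2ccccc2)C(OCc2ccccc2)=CO1)c1ccccc1
F4 | step 4 | (1S,2S,3R,6S)-6-benzoyloxy-1,2,3-tris(benzyloxy)cyclohex-4-ene-1-carbaldehyde | c1ccccc1CO[C@@H]1C=C[C@H](OC(=O)c2ccccc2)[C@@](OCc2ccccc2)(C=O)[C@H]1OCc1ccccc1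
F5 | step 1 | 4,5,6-tri-O-benzyl-1,2-dideoxy-D-manno-hept-1-ynitol | C#C[C@@H](O)[C@@H](OCc1ccccc1)[C@H](OCc1ccccc1)[C@H](OCc1ccccc1)CO
F6 | step 1 | 2,3,4-tri-O-benzyl-6,7-dideoxy-D-manno-hept-6-ynopyranose | C#C[C@@H]1[C@@H](OCc2ccccc2)[C@H](OCc2ccccc2)[C@H](OCc2ccccc2)C(O)O1
F7 | step 1 | 2,3,4-tri-O-benzyl-6,7-dideoxy-D-manno-hept-6-ynono-1,5-lactone | C#C[C@@H]1[C@@H](OCc2ccccc2)[C@H](OCc2ccccc2)[C@H](OCc2ccccc2)C(=O)O1
F8 | step 1 | 2,3,4-tri-O-benzyl-6,7-dideoxy-D-manno-hept-6-ynonic acid | C#C[C@@H](O)[C@@H](OCc1ccccc1)[C@H](OCc1ccccc1)[C@H](OCc1ccccc1)C(=O)O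
F9 | step 3 | lactone 5 with the ethynyl group turned into a (Z)-2-(pinacolboryl)vinyl group | CC1(C)OB(/C=C\[C@H]2[C@@H](OCc3ccccc3)[C@H](OCc3ccccc3)[C@H](OCc3ccccc3)C(=O)O2)OC1(C)C
F10 | step 3 | potassium (Z)-alkenyltrifluoroborate derived from F9 | [K+].F[B-](F)(F)/C=C\[C@H]1[C@@H](OCc2ccccc2)[C@H](OCc2ccccc2)[C@H](OCc2ccccc2)C(=O)O1
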